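(All runs were computed for an exercise, and the scatter is random.)

**Two runs.** Monday's run, with 2.1 µM of enzyme, holds 11.3% of target at 20.0 h. Thursday's run, with 0.56 µM, holds 24.8% at that time and is still climbing. So target is lost as well as made, and the loss grows with enzyme. My balance: c(target) changes by s − c(target)/τ, with s the supply from the dissolving solid and τ the target lifetime, taken as inversely proportional to enzyme. Then c(target) approaches a ceiling sτ, a steady state, and the gap shrinks by the factor e every τ.

| flask | solid substrate | enzyme | remark | time |
|---|---|---|---|---|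
| Thursday's | 0.020 M | 0.56 µM | run made earlier |  |
| Tuesday's | 0.020 M | 1.2 µM | run made earlier |  |
| Monday's | 0.020 M | 2.1 µM | run made earlier |  |
| Sunday's | 0.054 M | 2 µM | run made earlier |  |
| noon | 0.020 M | 2.0 µM |  | 30 h |
| midnight | 0.080 M | 0.60 µM |  | 30 h |

| run | time / h | target / % |
|---|---|---|
| Thursday's | 2.00 | 2.2 |
| Thursday's | 5.00 | 6.6 |
| Thursday's | 10.0 | 13.1 |
| Thursday's | 15.0 | 19.8 |
| Thursday's | 20.0 | 24.8 |
| Tuesday's | 1.50 | 1.9 |
| Tuesday's | 3.00 | 4.4 |
| Tuesday's | 6.00 | 7.7 |
| Tuesday's | 12.0 | 13.7 |
| Tuesday's | 20.0 | 17.7 |
| Monday's | 1.50 | 2.5 |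
| Monday's | 3.00 | 4.1 |
| Monday's | 6.00 | 6.4 |
| Monday's | 12.0 | 9.8 |
| Monday's | 20.0 | 11.3 |
| Sunday's | 2.00 | 1.4 |
| Sunday's | 5.00 | 2.8 |
| Sunday's | 10.0 | 3.5 |
| Sunday's | 15.0 | 4.2 |
| Sunday's | 20.0 | 3.9 |

(each reading ± 0.3 percentage points)

- given per volume of solution although it is solid: solid substrate
- at the start none of the solid substrate is in solution
- what has only dissolved of solid substrate counts as not reacted

1. which of the two ends with the higher amount of target, in percent of the solid substrate charged ("neither" if they lie within 2 percentage points) (noon / midnight / neither)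
2. target at the end, in percent of the solid substrate charged, noon
3. target at the end, in percent of the solid substrate charged, midnight

**What matters.** Enzyme must be known well, since in this balance the ceiling moves inversely with it. The solid charge acts as a divisor in these two runs at like enzyme: Sunday's run, with 0.054 M and 2 µM of enzyme, reads 2.11 mM of target at its last reading, Monday's, with 0.020 M and 2.1 µM, reads 2.26 mM. Time counts less at noon's enzyme than at Thursday's: Monday's run gained 1.5 percentage points over its last 8.00 h, Thursday's run 5 points over its last 5.00 h. At midnight, with enzyme near Thursday's, time counts, and s with it.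

**The numbers.** Monday's first reading gives s = 0.333 mM h⁻¹. Its last reading, taken as the ceiling, gives the target lifetime at Monday's enzyme, ceiling over supply, τ = 6.78 h, a reading with its scatter. On Thursday's run this gives 23.1% at its last reading, which stands at 24.8%. With the same s, my reckoning gives noon τ = 7.12 h and 11.7%, and midnight τ = 23.7 h and 7.09%. So my answer is noon, ahead by 4.6 points.

**The flask.** The forecast says noon, with 12.5% (11.3% to 13.8%) for noon and 7.2% (5% to 10.5%) for midnight, adding of midnight: "This is an extrapolation, so it is less certain". The simulation gives noon, with 12.8% for noon against 8.36% for midnight.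

    starting material + enzyme ⇌ complex (K = 1100 M⁻¹, k = 53400 M⁻¹ min⁻¹)
    complex ⇌ enzyme + target (K = 0.00720 M, k = 90.6 min⁻¹)
    enzyme + target → enzyme + over-reaction product (k = 1860 M⁻¹ min⁻¹)
    solid substrate ⇌ starting material, rate k4*(cs4 - [starting material]) while solid is left; crystals form when [starting material] > cs4 (solubility = 19.0 mM, k = 3.76 × 10⁻⁴ min⁻¹)

**Lifetime again.** At noon, target has a half-life of 4.4 h by the step to over-reaction product at 30.0 h, short against the run's 30 h. My τ for noon corresponds to a half-life of 4.94 h. For a flask like noon but with 5.0 × 10⁻⁷ M of enzyme, my reckoning gives τ = 28.5 h and 30.9%. Its computed result is 35.5%.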